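**Retrosynthetic overview**

1. The target is a biflavone ether. Unit 1 (rings A, C, B; 5-OH, 7-OMe, 4'-OMe) carries at C8 of ring A the oxygen of ring E, the 4'-oxyphenyl ring of unit 2 (apigenin).
2. Feature used: C2 of unit 1 is a single carbon held between C3 (the acetyl methyl of a ring A acetophenone) and C1' of ring B. C2–C3 and C2–C1' are therefore cut together, and C2 is supplied as CO between 4-bromoanisole and the ring A 2-hydroxyacetophenone that already bears the C8 ether and benzyl-protected unit 2. Acid then closes ring C, and BCl3 frees the three phenols.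
3. The acetophenone precursor gets the pyranone of unit 2 by Baker–Venkataraman transfer and cyclodehydration from a 4-aryloxybenzoic acid and 2-hydroxy-4,6-bis(benzyloxy)acetophenone. The ring A acetyl group is placed by Fries rearrangement before any benzyl ether is in the molecule, and the phenol is then masked as a methoxymethyl ether.
4. The C8–O diaryl ether comes from SNAr of a Dakin-derived 2,6-dioxygenated phenol on methyl 4-fluorobenzoate.
5. Ring order: all benzene rings are bought; the pyranone of unit 2 is closed in step 11 and ring C of unit 1 in step 13.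

Key step: step 12

Remark: the target has no stereocentre, so no step needs stereocontrol.

**Step 1**
Reactants: 1 2-hydroxy-4,6-dimethoxybenzaldehyde
Product: 2 2-(methoxymethoxy)-4,6-dimethoxybenzaldehyde
Conditions: NaH, MOMCl, DMF, 0 °C → rt
Reagents that add atoms: chloromethyl methyl ether, COCCl
Why: Williamson-type O-alkylation of the sodium phenoxide with MOMCl masks the oxygen that later becomes O1 of unit 1, and the aldehyde has no α-hydrogen to interfere.

**Step 2**
Reactants: 2 2-(methoxymethoxy)-4,6-dimethoxybenzaldehyde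
Product: 4 2-(methoxymethoxy)-4,6-dimethoxyphenol, via aryl formate 3 (not isolated)
Conditions: mCPBA, CH2Cl2, 0 °C → rt; aq. NaHCO3 wash; then K2CO3 (cat.), MeOH, rt
Reagents that add atoms: 3-chloroperbenzoic acid, O=C(OO)c1cccc(Cl)c1
Why: Dakin-type oxidation, in which Baeyer–Villiger migration of the electron-rich trialkoxyaryl group gives the formate and base methanolysis releases the phenol, turns the formyl carbon into the future C8 ether oxygen.

**Step 3**
Reactants: 4 2-(methoxymethoxy)-4,6-dimethoxyphenol; 5 methyl 4-fluorobenzoate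
Product: 6 methyl 4-[2-(methoxymethoxy)-4,6-dimethoxyphenoxy]benzoate
Conditions: Cs2CO3, DMSO (degassed), 100 °C
Reagents that add atoms: none
Why: SNAr, in which the electron-rich caesium phenoxide displaces fluoride para to the ester through an ester-stabilised Meisenheimer intermediate, forms the diaryl ether.

**Step 4**
Reactants: 6 methyl 4-[2-(methoxymethoxy)-4,6-dimethoxyphenoxy]benzoate
Product: 7 methyl 4-(2-hydroxy-4,6-dimethoxyphenoxy)benzoate
Conditions: conc. HCl (cat.), MeOH, 50 °C
Reagents that add atoms: none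
Why: Acid-catalysed acetal exchange with methanol removes the methoxymethyl group while the methyl ester, the aryl methyl ethers and the diaryl ether are inert.

**Step 5**
Reactants: 7 methyl 4-(2-hydroxy-4,6-dimethoxyphenoxy)benzoate
Product: 10 methyl 4-(3-acetyl-2-hydroxy-4,6-dimethoxyphenoxy)benzoate, via aryl acetate 8 (not isolated), via difluoroboron chelate 9 (not isolated)
Conditions: Ac2O, BF3·OEt2, AcOH, 80 °C; then NaOAc, MeOH–H2O, 60 °C
Reagents that add atoms: acetic anhydride, CC(=O)OC(C)=O
Why: O-acetylation followed by BF3-mediated Fries rearrangement should deliver the acetyl group to the only free position ortho to the phenol oxygen, because only that isomer is held as the six-membered difluoroboron chelate, and no benzyl ether is yet present to be cleaved by the Lewis acid.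

**Step 6**
Reactants: 10 methyl 4-(3-acetyl-2-hydroxy-4,6-dimethoxyphenoxy)benzoate
Product: 11 methyl 4-[3-acetyl-2-(methoxymethoxy)-4,6-dimethoxyphenoxy]benzoate
Conditions: NaH (1.1 equiv), MOMCl, DMF, 0 °C → rt
Reagents that add atoms: chloromethyl methyl ether, COCCl
Why: Selective deprotonation of the phenol over the ketone and O-alkylation (Williamson) masks the hydroxyl so that it cannot compete as acyl acceptor in step 9.

**Step 7**
Reactants: 11 methyl 4-[3-acetyl-2-(methoxymethoxy)-4,6-dimethoxyphenoxy]benzoate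
Product: 12 4-[3-acetyl-2-(methoxymethoxy)-4,6-dimethoxyphenoxy]benzoic acid
Conditions: LiOH·H2O, THF–MeOH–H2O, 40 °C; then 1 M HCl to pH 4, 0 °C
Reagents that add atoms: lithium hydroxide, [Li+].[OH-]
Why: Saponification of the methyl ester by acyl–oxygen cleavage leaves the base-stable methoxymethyl ether and the hindered aryl ketone untouched.

**Step 8**
Reactants: 13 2,4,6-trihydroxyacetophenone
Product: 14 1-[2,4-bis(benzyloxy)-6-hydroxyphenyl]ethanone
Conditions: BnBr (2.1 equiv), K2CO3, DMF, rt
Reagents that add atoms: benzyl bromide, BrCc1ccccc1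
Why: Williamson benzylation stops at the dibenzyl ether because the last hydroxyl is locked in a hydrogen bond to the acetyl carbonyl and is the least nucleophilic.

**Step 9**
Reactants: 12 4-[3-acetyl-2-(methoxymethoxy)-4,6-dimethoxyphenoxy]benzoic acid; 14 1-[2,4-bis(benzyloxy)-6-hydroxyphenyl]ethanone
Product: 15 2-acetyl-3,5-bis(benzyloxy)phenyl 4-[3-acetyl-2-(methoxymethoxy)-4,6-dimethoxyphenoxy]benzoate
Conditions: DCC, DMAP (cat.), CH2Cl2, 0 °C → rt
Reagents that add atoms: none
Why: Steglich esterification through the acylpyridinium species acylates the only free phenol under neutral conditions that spare the methoxymethyl ether.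

**Step 10**
Reactants: 15 2-acetyl-3,5-bis(benzyloxy)phenyl 4-[3-acetyl-2-(methoxymethoxy)-4,6-dimethoxyphenoxy]benzoate
Product: 16 1-[2,4-bis(benzyloxy)-6-hydroxyphenyl]-3-{4-[3-acetyl-2-(methoxymethoxy)-4,6-dimethoxyphenoxy]phenyl}propane-1,3-dione
Conditions: KOH (powdered), pyridine, 50 °C; then aq. AcOH, 0 °C
Reagents that add atoms: none
Why: Baker–Venkataraman rearrangement, in which the enolate of the acetyl group ortho to the ester takes the aroyl group through a six-membered transition state, is intramolecular and so should outrun any reaction of the distant, doubly ortho-substituted ring A acetyl group, which cannot reach the ester.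

**Step 11**
Reactants: 16 1-[2,4-bis(benzyloxy)-6-hydroxyphenyl]-3-{4-[3-acetyl-2-(methoxymethoxy)-4,6-dimethoxyphenoxy]phenyl}propane-1,3-dione
Product: 17 1-[2-hydroxy-4,6-dimethoxy-3-(4-{5,7-bis(benzyloxy)-4-oxo-4H-chromen-2-yl}phenoxy)phenyl]ethanone
Conditions: conc. HCl (cat.), MeOH–THF, 60 °C
Reagents that add atoms: none
Why: Acid-catalysed cyclodehydration (addition of the phenol to the aroyl carbonyl, then loss of water) closes the pyranone of unit 2, and the same acid transfers the methoxymethyl group to methanol, so the formaldehyde equivalent is trapped as an inert acetal.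

**Step 12**
Reactants: 17 1-[2-hydroxy-4,6-dimethoxy-3-(4-{5,7-bis(benzyloxy)-4-oxo-4H-chromen-2-yl}phenoxy)phenyl]ethanone; 18 4-bromoanisole; 19 carbon monoxide
Product: 20 1-[2-hydroxy-4,6-dimethoxy-3-(4-{5,7-bis(benzyloxy)-4-oxo-4H-chromen-2-yl}phenoxy)phenyl]-3-(4-methoxyphenyl)propane-1,3-dione
Conditions: NaN(SiMe3)2 (3.3 equiv), THF, 0 °C; then 18, Pd(OAc)2 (5 mol%), Xantphos (6 mol%), CO (1 atm), 1,4-dioxane, 80 °C; then AcOH
Reagents that add atoms: none
Why: Pd(OAc)2 is reduced in the flask to a zerovalent palladium–Xantphos complex that adds oxidatively to the C–Br bond of 18, and CO insertion gives a divalent aroylpalladium bromide in which C2–C1' is already formed. The sodium enolate of the acetyl group of 17 (the phenol is deprotonated first, then the methyl ketone) displaces bromide and reductive elimination forms C2–C3; acylation at the phenoxide oxygen instead would give the aryl 4-methoxybenzoate, which the same base carries on to the same diketonate by Baker–Venkataraman transfer. The closest known reactions are the palladium-catalysed carbonylative α-arylation of aryl methyl ketones with aryl bromides and the carbonylative flavone synthesis from 2-hydroxyacetophenones. No ring is closed and no stereocentre is formed here; ring C is left for step 13. The step needs CO insertion to outrun direct α-arylation, which the wide bite angle of Xantphos and the CO atmosphere favour, and it needs a single acylation, which follows because the product is deprotonated at once to a stabilised diketonate and because the acetyl methyl is the only enolisable position of 17. The hindered silylamide is chosen over an alkoxide so that the aroylpalladium is not drained off as an ester and the pyranone of unit 2 is not opened by conjugate addition.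

**Step 13**
Reactants: 20 1-[2-hydroxy-4,6-dimethoxy-3-(4-{5,7-bis(benzyloxy)-4-oxo-4H-chromen-2-yl}phenoxy)phenyl]-3-(4-methoxyphenyl)propane-1,3-dione
Product: 21 8-{4-[5,7-bis(benzyloxy)-4-oxo-4H-chromen-2-yl]phenoxy}-5,7-dimethoxy-2-(4-methoxyphenyl)-4H-chromen-4-one
Conditions: H2SO4 (cat.), AcOH, 70 °C
Reagents that add atoms: none
Why: Acid-catalysed cyclodehydration of the 1-(2-hydroxyaryl)-1,3-diketone closes ring C of unit 1 through the single free phenol, which fixes the ether at C8 and the methoxy groups at C5 and C7.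

**Step 14**
Reactants: 21 8-{4-[5,7-bis(benzyloxy)-4-oxo-4H-chromen-2-yl]phenoxy}-5,7-dimethoxy-2-(4-methoxyphenyl)-4H-chromen-4-one
Product: 22 8-[4-(5,7-dihydroxy-4-oxo-4H-chromen-2-yl)phenoxy]-5-hydroxy-7-methoxy-2-(4-methoxyphenyl)-4H-chromen-4-one (CNP0259871.0)
Conditions: BCl3 (8 equiv), pentamethylbenzene, CH2Cl2, −78 °C → rt (monitored); then MeOH–H2O
Reagents that add atoms: none
Why: Lewis-acid ether cleavage with BCl3 removes both benzyl groups (pentamethylbenzene traps the benzyl cations) and, by chelation to the C4 carbonyl, the peri C5 methyl ether of unit 1, while the non-chelated 7- and 4'-methyl ethers and the diaryl ether should survive.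

**Compound list**

1 | 2-hydroxy-4,6-dimethoxybenzaldehyde | COc1cc(O)c(C=O)c(OC)c1 | starting material
2 | 2-(methoxymethoxy)-4,6-dimethoxybenzaldehyde | COCOc1cc(OC)cc(OC)c1C=O | intermediate
3 | 2-(methoxymethoxy)-4,6-dimethoxyphenyl formate (not isolated) | COCOc1cc(OC)cc(OC)c1OC=O | intermediate
4 | 2-(methoxymethoxy)-4,6-dimethoxyphenol | COCOc1cc(OC)cc(OC)c1O | intermediate
5 | methyl 4-fluorobenzoate | COC(=O)c1ccc(F)cc1 | starting material
6 | methyl 4-[2-(methoxymethoxy)-4,6-dimethoxyphenoxy]benzoate | COCOc1cc(OC)cc(OC)c1Oc1ccc(C(=O)OC)cc1 | intermediate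
7 | methyl 4-(2-hydroxy-4,6-dimethoxyphenoxy)benzoate | COC(=O)c1ccc(Oc2c(O)cc(OC)cc2OC)cc1 | intermediate
8 | methyl 4-(2-acetoxy-4,6-dimethoxyphenoxy)benzoate (not isolated) | COC(=O)c1ccc(Oc2c(OC(C)=O)cc(OC)cc2OC)cc1 | intermediate
9 | difluoroboron O,O-chelate of 10 (not isolated) | CC1=[O+][B-](F)(F)Oc2c(Oc3ccc(C(=O)OC)cc3)c(OC)cc(OC)c12 | intermediate
10 | methyl 4-(3-acetyl-2-hydroxy-4,6-dimethoxyphenoxy)benzoate | CC(=O)c1c(O)c(Oc2ccc(C(=O)OC)cc2)c(OC)cc1OC | intermediate
11 | methyl 4-[3-acetyl-2-(methoxymethoxy)-4,6-dimethoxyphenoxy]benzoate | CC(=O)c1c(OCOC)c(Oc2ccc(C(=O)OC)cc2)c(OC)cc1OC | intermediate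
12 | 4-[3-acetyl-2-(methoxymethoxy)-4,6-dimethoxyphenoxy]benzoic acid | CC(=O)c1c(OCOC)c(Oc2ccc(C(=O)O)cc2)c(OC)cc1OC | intermediate
13 | 2,4,6-trihydroxyacetophenone | CC(=O)c1c(O)cc(O)cc1O | starting material
14 | 1-[2,4-bis(benzyloxy)-6-hydroxyphenyl]ethanone | CC(=O)c1c(O)cc(OCc2ccccc2)cc1OCc1ccccc1 | intermediate
15 | 2-acetyl-3,5-bis(benzyloxy)phenyl 4-[3-acetyl-2-(methoxymethoxy)-4,6-dimethoxyphenoxy]benzoate | CC(=O)c1c(OCOC)c(Oc2ccc(C(=O)Oc3cc(OCc4ccccc4)cc(OCc4ccccc4)c3C(C)=O)cc2)c(OC)cc1OC | intermediate
16 | 1-[2,4-bis(benzyloxy)-6-hydroxyphenyl]-3-{4-[3-acetyl-2-(methoxymethoxy)-4,6-dimethoxyphenoxy]phenyl}propane-1,3-dione | CC(=O)c1c(OCOC)c(Oc2ccc(C(=O)CC(=O)c3c(O)cc(OCc4ccccc4)cc3OCc3ccccc3)cc2)c(OC)cc1OC | intermediate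
17 | 1-[2-hydroxy-4,6-dimethoxy-3-(4-{5,7-bis(benzyloxy)-4-oxo-4H-chromen-2-yl}phenoxy)phenyl]ethanone | CC(=O)c1c(O)c(Oc2ccc(-c3cc(=O)c4c(OCc5ccccc5)cc(OCc5ccccc5)cc4o3)cc2)c(OC)cc1OC | intermediate
18 | 4-bromoanisole | COc1ccc(Br)cc1 | starting material
19 | carbon monoxide | [C-]#[O+] | starting material
20 | 1-[2-hydroxy-4,6-dimethoxy-3-(4-{5,7-bis(benzyloxy)-4-oxo-4H-chromen-2-yl}phenoxy)phenyl]-3-(4-methoxyphenyl)propane-1,3-dione | COc1ccc(C(=O)CC(=O)c2c(O)c(Oc3ccc(-c4cc(=O)c5c(OCc6ccccc6)cc(OCc6ccccc6)cc5o4)cc3)c(OC)cc2OC)cc1 | intermediate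
21 | 8-{4-[5,7-bis(benzyloxy)-4-oxo-4H-chromen-2-yl]phenoxy}-5,7-dimethoxy-2-(4-methoxyphenyl)-4H-chromen-4-one | COc1ccc(-c2cc(=O)c3c(OC)cc(OC)c(Oc4ccc(-c5cc(=O)c6c(OCc7ccccc7)cc(OCc7ccccc7)cc6o5)cc4)c3o2)cc1 | intermediate
22 | 8-[4-(5,7-dihydroxy-4-oxo-4H-chromen-2-yl)phenoxy]-5-hydroxy-7-methoxy-2-(4-methoxyphenyl)-4H-chromen-4-one | COc1ccc(-c2cc(=O)c3c(O)cc(OC)c(Oc4ccc(-c5cc(=O)c6c(O)cc(O)cc6o5)cc4)c3o2)cc1 | target

**Step count**

Total steps: 14. Longest linear sequence: 13 (steps 1–7, then 9–14); step 8 is a one-step side branch.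

**Steps most likely to fail**

Step 12. Direct α-arylation without CO uptake, capture of the aroylpalladium by the silylamine, or sequestration of the catalyst by the chelating phenoxide–enolate could starve the carbonylative pathway. The fallback sets out from 17 and drops the palladium chemistry. O-Acylation with 4-methoxybenzoyl chloride in pyridine with DMAP would give 2-acetyl-3,5-dimethoxy-6-(4-{5,7-bis(benzyloxy)-4-oxo-4H-chromen-2-yl}phenoxy)phenyl 4-methoxybenzoate F1. Treatment with powdered KOH in pyridine at 50 °C (Baker–Venkataraman rearrangement) would then move the aroyl group to carbon, and the route is rejoined at 20.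

Step 5. The acyl group may migrate to the position between the two methoxy groups (para to the phenol), or the Lewis acid may start to cleave a methyl ether at the temperature needed. The fallback sets out from 7 and uses a boron-templated ortho-acylation with a nitrile instead of a Fries rearrangement. BCl3 (about 1 equiv) binds the phenol oxygen and delivers acetonitrile (with AlCl3 as co-acid, 1,2-dichloroethane, 0 → 60 °C) to the adjacent carbon only, giving the ketimine methyl 4-(3-ethanimidoyl-2-hydroxy-4,6-dimethoxyphenoxy)benzoate F2 as its boron complex. Warm aqueous HCl hydrolyses it, and the route is rejoined at 10.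

Step 14. The C5 methyl ether may cleave incompletely at a temperature that still spares the 7- and 4'-methyl ethers, and benzyl cations may alkylate the electron-rich rings. The fallback sets out from 21 and separates the two tasks. Hydrogenolysis (H2, Pd/C, THF–MeOH, rt) would remove the benzyl groups without any cation and give 8-[4-(5,7-dihydroxy-4-oxo-4H-chromen-2-yl)phenoxy]-5,7-dimethoxy-2-(4-methoxyphenyl)-4H-chromen-4-one F3. Chelation-controlled peri-demethylation with AlCl3 in MeCN at 50 °C would then cleave only the C5 methyl ether, and the route ends at 22.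

**Further compounds**

F1 | step 12 | 2-acetyl-3,5-dimethoxy-6-(4-{5,7-bis(benzyloxy)-4-oxo-4H-chromen-2-yl}phenoxy)phenyl 4-methoxybenzoate | CC(=O)c1c(OC(=O)c2ccc(OC)cc2)c(Oc2ccc(-c3cc(=O)c4c(OCc5ccccc5)cc(OCc5ccccc5)cc4o3)cc2)c(OC)cc1OC
F2 | step 5 | methyl 4-(3-ethanimidoyl-2-hydroxy-4,6-dimethoxyphenoxy)benzoate | CC(=N)c1c(O)c(Oc2ccc(C(=O)OC)cc2)c(OC)cc1OC
F3 | step 14 | 8-[4-(5,7-dihydroxy-4-oxo-4H-chromen-2-yl)phenoxy]-5,7-dimethoxy-2-(4-methoxyphenyl)-4H-chromen-4-one | COc1ccc(-c2cc(=O)c3c(OC)cc(OC)c(Oc4ccc(-c5cc(=O)c6c(O)cc(O)cc6o5)cc4)c3o2)cc1
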